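**Retrosynthetic overview**
1. Target 27 ⇐ buffered oxidation of ring allylic alcohol 26 (from TBS ether 25); the base-sensitive enone is unveiled only in the last step.
2. Hexaene ester 25 ⇐ HWE of C20 aldehyde 21 with C5 phosphonate 24; 21 ⇐ HWE of C15 aldehyde 17 with phosphonate 18; 17 ⇐ Suzuki coupling of ring iodoalkene 12 with boronate 14.
3. 12 ⇐ enantiopure hydroxy ester 8 (ester → aldehyde → Takai iodo-olefination); 8 ⇐ camphanate resolution of racemic trans-hydroxy ester 6.
4. The only ring is made first: intermolecular Michael addition of methyl acetoacetate to mesityl oxide (quaternary carbon–methine bond), then aldol ring closure to keto ester 5.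

Assumption: the ring stereocentre of the target is read as (S) (CIP order ring C2 > ring C6 > chain > H), and (1S)-(−)-camphanic chloride and triethyl 3-methyl-4-phosphonocrotonate count as stock chemicals.

**Route**

Step 1
Reactants: 1 mesityl oxide (4-methylpent-3-en-2-one); 2 methyl acetoacetate
Product: 5 methyl (1RS)-2,6,6-trimethyl-4-oxocyclohex-2-ene-1-carboxylate, via Michael adduct 3 (not isolated), via aldol adduct 4 (not isolated)
Conditions: ZnCl2 (0.2 equiv), toluene–heptane, reflux, Dean–Stark, 48 h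
Reagents that add atoms: none
Why: Lewis-acid-promoted Michael addition of the acetoacetate enol to the β,β-dimethyl enone forms the quaternary-carbon-to-methine bond, and the 1,5-diketone closes by intramolecular aldol condensation (Robinson-type annulation, as for Hagemann's ester) to the ring, whose new methine centre is formed racemic and is still base-labile.

Step 2
Reactants: 5 methyl (1RS)-2,6,6-trimethyl-4-oxocyclohex-2-ene-1-carboxylate
Product: 6 methyl (1RS,4RS)-4-hydroxy-2,6,6-trimethylcyclohex-2-ene-1-carboxylate (trans racemate)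
Conditions: NaBH4, CeCl3·7H2O, MeOH, −20 → 0 °C; silica chromatography
Reagents that add atoms: none
Why: Luche 1,2-reduction removes the vinylogous β-keto ester acidity and so freezes the ring methine centre, while substrate control (hydride expected anti to the axial ring methyl) sets the carbinol centre mainly trans and the cis racemate is removed on silica.

Step 3
Reactants: 6 methyl (1RS,4RS)-4-hydroxy-2,6,6-trimethylcyclohex-2-ene-1-carboxylate
Product: 7 methyl (1S,4S)-2,6,6-trimethyl-4-{[(1S,4R)-4,7,7-trimethyl-3-oxo-2-oxabicyclo[2.2.1]heptane-1-carbonyl]oxy}cyclohex-2-ene-1-carboxylate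
Conditions: (1S)-(−)-camphanic chloride, Et3N, DMAP (cat.), CH2Cl2, 0 °C → rt; fractional crystallisation (hexane–EtOAc), then chromatography of the mother liquor
Reagents that add atoms: (1S)-(−)-camphanic chloride, O=C(Cl)[C@@]12CC[C@@](C)(C(=O)O1)C2(C)C
Why: Classical resolution by acylation gives two diastereomeric camphanates that differ at the carbinol carbon next to the auxiliary and are separated physically, which secures the (S) ring methine centre of the target (assignment by X-ray against the known camphanoyl centres).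

Step 4
Reactants: 7 the (1S,4S) camphanate
Product: 8 methyl (1S,4S)-4-hydroxy-2,6,6-trimethylcyclohex-2-ene-1-carboxylate
Conditions: K2CO3 (0.5 equiv), MeOH, 0 °C → rt
Reagents that add atoms: none
Why: Base-catalysed transesterification cleaves the secondary camphanate, whereas the ring methyl ester, flanked by a quaternary carbon and a trisubstituted alkene, is too hindered to react or enolise, so both centres are kept.

Step 5
Reactants: 8 methyl (1S,4S)-4-hydroxy-2,6,6-trimethylcyclohex-2-ene-1-carboxylate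
Product: 9 methyl (1S,4S)-4-[(tert-butyldimethylsilyl)oxy]-2,6,6-trimethylcyclohex-2-ene-1-carboxylate
Conditions: TBSCl, imidazole, DMF, rt
Reagents that add atoms: tert-butyldimethylsilyl chloride, CC(C)(C)[Si](C)(C)Cl
Why: Standard silyl ether formation; the TBS group carries the ring oxygen through hydride, organometallic and basic steps and keeps the ring methine hydrogen merely allylic.

Step 6
Reactants: 9 the TBS ether ester
Product: 10 {(1S,4S)-4-[(tert-butyldimethylsilyl)oxy]-2,6,6-trimethylcyclohex-2-en-1-yl}methanol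
Conditions: LiAlH4, Et2O, 0 °C → rt
Reagents that add atoms: none
Why: Hydride reduction of the hindered ester to the primary alcohol is non-enolising, so the adjacent centre is untouched.

Step 7
Reactants: 10 the primary alcohol
Product: 11 (1S,4S)-4-[(tert-butyldimethylsilyl)oxy]-2,6,6-trimethylcyclohex-2-ene-1-carbaldehyde
Conditions: Dess–Martin periodinane, NaHCO3, CH2Cl2, 0 °C → rt; used crude at once
Reagents that add atoms: none
Why: Buffered Dess–Martin oxidation gives the α-branched β,γ-unsaturated aldehyde without base or strong acid, so the α-centre neither epimerises nor moves into conjugation.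

Step 8
Reactants: 11 the aldehyde
Product: 12 tert-butyl({(1S,4S)-4-[(E)-2-iodoethenyl]-3,5,5-trimethylcyclohex-2-en-1-yl}oxy)dimethylsilane
Conditions: CrCl2 (6 equiv), CHI3 (2 equiv), THF–1,4-dioxane (1:6), 0 °C → rt, dark
Reagents that add atoms: iodoform, IC(I)I
Why: Takai iodo-olefination is non-basic, tolerates hindered α-chiral aldehydes and gives the (E)-iodoalkene, after which the ring centre is only allylic and configurationally safe.

Step 9
Reactants: 13 ethyl but-2-ynoate
Product: 14 ethyl (Z)-3-(4,4,5,5-tetramethyl-1,3,2-dioxaborolan-2-yl)but-2-enoate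
Conditions: B2pin2 (1.1 equiv), CuCl (3 mol%), NaOtBu (6 mol%), Xantphos (3 mol%), MeOH (2 equiv), THF, rt
Reagents that add atoms: bis(pinacolato)diboron, CC1(C)OB(OC1(C)C)B1OC(C)(C)C(C)(C)O1
Why: Copper-catalysed borylcupration of the ynoate followed by protonation is a syn addition with boron at the β-carbon, giving one geometrically defined β-boryl enoate.

Step 10
Reactants: 12 the ring iodoalkene; 14 the boronate
Product: 15 ethyl (2E,4E)-5-{(1S,4S)-4-[(tert-butyldimethylsilyl)oxy]-2,6,6-trimethylcyclohex-2-en-1-yl}-3-methylpenta-2,4-dienoate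
Conditions: Pd(dppf)Cl2 (5 mol%), K3PO4 (3 equiv), THF–H2O (5:1), 45 °C
Reagents that add atoms: none
Why: Suzuki–Miyaura coupling proceeds with retention at both sp2 carbons, so the geometry of the iodide and of the boronate is carried into the (2E,4E)-dienoate, and phosphate base cannot touch the allylic ring centre.

Step 11
Reactants: 15 the C15 dienoate
Product: 16 (2E,4E)-5-{(1S,4S)-4-[(tert-butyldimethylsilyl)oxy]-2,6,6-trimethylcyclohex-2-en-1-yl}-3-methylpenta-2,4-dien-1-ol
Conditions: i-Bu2AlH (2.5 equiv), CH2Cl2, −78 °C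
Reagents that add atoms: none
Why: 1,2-Reduction of the conjugated ester by i-Bu2AlH gives the allylic alcohol without touching alkenes or the silyl ether.

Step 12
Reactants: 16 the C15 dienol
Product: 17 (2E,4E)-5-{(1S,4S)-4-[(tert-butyldimethylsilyl)oxy]-2,6,6-trimethylcyclohex-2-en-1-yl}-3-methylpenta-2,4-dienal
Conditions: MnO2 (activated, 20 equiv), CH2Cl2, rt
Reagents that add atoms: none
Why: MnO2 oxidises the primary allylic alcohol selectively under neutral conditions, with no isomerisation.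

Step 13
Reactants: 17 the C15 dienal; 18 ethyl (E)-4-(diethoxyphosphoryl)-3-methylbut-2-enoate
Product: 19 ethyl (2E,4E,6E,8E)-9-{(1S,4S)-4-[(tert-butyldimethylsilyl)oxy]-2,6,6-trimethylcyclohex-2-en-1-yl}-3,7-dimethylnona-2,4,6,8-tetraenoate
Conditions: 18 (1.5 equiv), LiN(SiMe3)2 (1.4 equiv), DMPU, THF, −78 °C; then 17, −78 → −20 °C, dark
Reagents that add atoms: none
Why: Horner–Wadsworth–Emmons olefination with the allylic phosphonate carbanion gives the new disubstituted double bond E, and the lithium counter-ion with DMPU at low temperature keeps the trisubstituted double bond of the reagent largely E (minor 2Z isomer removed by chromatography).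

Step 14
Reactants: 19 the C20 tetraenoate
Product: 20 (2E,4E,6E,8E)-9-{(1S,4S)-4-[(tert-butyldimethylsilyl)oxy]-2,6,6-trimethylcyclohex-2-en-1-yl}-3,7-dimethylnona-2,4,6,8-tetraen-1-ol
Conditions: i-Bu2AlH (2.5 equiv), CH2Cl2, −78 °C, dark
Reagents that add atoms: none
Why: Same 1,2-reduction of a conjugated ester as in step 11.

Step 15
Reactants: 20 the C20 tetraenol
Product: 21 (2E,4E,6E,8E)-9-{(1S,4S)-4-[(tert-butyldimethylsilyl)oxy]-2,6,6-trimethylcyclohex-2-en-1-yl}-3,7-dimethylnona-2,4,6,8-tetraenal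
Conditions: MnO2 (activated, 20 equiv), CH2Cl2, rt, dark
Reagents that add atoms: none
Why: Neutral allylic oxidation as in step 12.

Step 16
Reactants: 22 methyl (E)-2-methylbut-2-enoate (methyl tiglate)
Product: 23 methyl (E)-4-bromo-2-methylbut-2-enoate
Conditions: NBS, AIBN (cat.), PhCF3, reflux; distillation
Reagents that add atoms: N-bromosuccinimide, BrN1C(=O)CCC1=O
Why: Wohl–Ziegler allylic bromination takes place mainly at the γ-methyl through the delocalised allylic radical, with the E geometry kept (regioisomer removed by distillation).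

Step 17
Reactants: 23 the allylic bromide
Product: 24 methyl (E)-4-(diethoxyphosphoryl)-2-methylbut-2-enoate
Conditions: P(OEt)3, neat, 140 °C (EtBr distilled off)
Reagents that add atoms: triethyl phosphite, CCOP(OCC)OCC
Why: Michaelis–Arbuzov reaction of the primary allylic bromide gives the phosphonate cleanly.

Step 18
Reactants: 21 the C20 tetraenal; 24 the C5 phosphonate
Product: 25 methyl (2E,4E,6E,8E,10E,12E)-13-{(1S,4S)-4-[(tert-butyldimethylsilyl)oxy]-2,6,6-trimethylcyclohex-2-en-1-yl}-2,6,10-trimethyltrideca-2,4,6,8,10,12-hexaenoate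
Conditions: 24 (1.5 equiv), LiN(SiMe3)2 (1.4 equiv), THF, −78 °C; then 21, −78 → 0 °C, dark
Reagents that add atoms: none
Why: Horner–Wadsworth–Emmons olefination of the polyenal gives the new double bond E and completes the hexaene methyl ester, the base being consumed by the phosphonate so the ring centre is not deprotonated.

Step 19
Reactants: 25 the silyl-protected hexaene ester
Product: 26 methyl (2E,4E,6E,8E,10E,12E)-13-[(1S,4S)-4-hydroxy-2,6,6-trimethylcyclohex-2-en-1-yl]-2,6,10-trimethyltrideca-2,4,6,8,10,12-hexaenoate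
Conditions: Bu4NF, AcOH (1 equiv each, excess), THF, 0 °C → rt, dark
Reagents that add atoms: none
Why: Fluoride desilylation buffered with acetic acid frees the ring allylic alcohol without harming the polyene ester.

Step 20
Reactants: 26 the ring allylic alcohol
Product: 27 methyl (2E,4E,6E,8E,10E,12E)-2,6,10-trimethyl-13-[(1S)-2,6,6-trimethyl-4-oxocyclohex-2-en-1-yl]trideca-2,4,6,8,10,12-hexaenoate
Conditions: Dess–Martin periodinane, NaHCO3, CH2Cl2, 0 °C, dark; neutral work-up
Reagents that add atoms: none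
Why: Buffered Dess–Martin oxidation of the secondary allylic alcohol gives the enone under base-free conditions, which erases the auxiliary carbinol centre and leaves the γ-methine (S) centre untouched.

**Compound list**
1 | mesityl oxide (4-methylpent-3-en-2-one) | CC(=O)C=C(C)C | starting material
2 | methyl acetoacetate | COC(=O)CC(C)=O | starting material
3 | methyl 2-acetyl-3,3-dimethyl-5-oxohexanoate (racemic Michael adduct) | COC(=O)C(C(C)=O)C(C)(C)CC(C)=O | intermediate
4 | methyl 2-hydroxy-2,6,6-trimethyl-4-oxocyclohexane-1-carboxylate (aldol adduct, stereoisomer mixture) | COC(=O)C1C(C)(O)CC(=O)CC1(C)C | intermediate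
5 | methyl (1RS)-2,6,6-trimethyl-4-oxocyclohex-2-ene-1-carboxylate | COC(=O)C1C(C)=CC(=O)CC1(C)C | intermediate
6 | methyl (1RS,4RS)-4-hydroxy-2,6,6-trimethylcyclohex-2-ene-1-carboxylate (trans racemate, both enantiomers written) | COC(=O)[C@@H]1C(C)=C[C@@H](O)CC1(C)C.COC(=O)[C@H]1C(C)=C[C@H](O)CC1(C)C | intermediate
7 | methyl (1S,4S)-2,6,6-trimethyl-4-{[(1S,4R)-4,7,7-trimethyl-3-oxo-2-oxabicyclo[2.2.1]heptane-1-carbonyl]oxy}cyclohex-2-ene-1-carboxylate | COC(=O)[C@@H]1C(C)=C[C@@H](OC(=O)[C@@]23CC[C@@](C)(C(=O)O2)C3(C)C)CC1(C)C | intermediate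
8 | methyl (1S,4S)-4-hydroxy-2,6,6-trimethylcyclohex-2-ene-1-carboxylate | COC(=O)[C@@H]1C(C)=C[C@@H](O)CC1(C)C | intermediate
9 | methyl (1S,4S)-4-[(tert-butyldimethylsilyl)oxy]-2,6,6-trimethylcyclohex-2-ene-1-carboxylate | COC(=O)[C@@H]1C(C)=C[C@@H](O[Si](C)(C)C(C)(C)C)CC1(C)C | intermediate
10 | {(1S,4S)-4-[(tert-butyldimethylsilyl)oxy]-2,6,6-trimethylcyclohex-2-en-1-yl}methanol | OC[C@@H]1C(C)=C[C@@H](O[Si](C)(C)C(C)(C)C)CC1(C)C | intermediate
11 | (1S,4S)-4-[(tert-butyldimethylsilyl)oxy]-2,6,6-trimethylcyclohex-2-ene-1-carbaldehyde | O=C[C@@H]1C(C)=C[C@@H](O[Si](C)(C)C(C)(C)C)CC1(C)C | intermediate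
12 | tert-butyl({(1S,4S)-4-[(E)-2-iodoethenyl]-3,5,5-trimethylcyclohex-2-en-1-yl}oxy)dimethylsilane | I/C=C/[C@@H]1C(C)=C[C@@H](O[Si](C)(C)C(C)(C)C)CC1(C)C | intermediate
13 | ethyl but-2-ynoate | CCOC(=O)C#CC | starting material
14 | ethyl (Z)-3-(4,4,5,5-tetramethyl-1,3,2-dioxaborolan-2-yl)but-2-enoate | CCOC(=O)/C=C(\C)B1OC(C)(C)C(C)(C)O1 | intermediate
15 | ethyl (2E,4E)-5-{(1S,4S)-4-[(tert-butyldimethylsilyl)oxy]-2,6,6-trimethylcyclohex-2-en-1-yl}-3-methylpenta-2,4-dienoate | CCOC(=O)/C=C(C)/C=C/[C@@H]1C(C)=C[C@@H](O[Si](C)(C)C(C)(C)C)CC1(C)C | intermediate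
16 | (2E,4E)-5-{(1S,4S)-4-[(tert-butyldimethylsilyl)oxy]-2,6,6-trimethylcyclohex-2-en-1-yl}-3-methylpenta-2,4-dien-1-ol | OC/C=C(C)/C=C/[C@@H]1C(C)=C[C@@H](O[Si](C)(C)C(C)(C)C)CC1(C)C | intermediate
17 | (2E,4E)-5-{(1S,4S)-4-[(tert-butyldimethylsilyl)oxy]-2,6,6-trimethylcyclohex-2-en-1-yl}-3-methylpenta-2,4-dienal | O=C/C=C(C)/C=C/[C@@H]1C(C)=C[C@@H](O[Si](C)(C)C(C)(C)C)CC1(C)C | intermediate
18 | ethyl (E)-4-(diethoxyphosphoryl)-3-methylbut-2-enoate (triethyl 3-methyl-4-phosphonocrotonate) | CCOC(=O)/C=C(\C)CP(=O)(OCC)OCC | starting material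
19 | ethyl (2E,4E,6E,8E)-9-{(1S,4S)-4-[(tert-butyldimethylsilyl)oxy]-2,6,6-trimethylcyclohex-2-en-1-yl}-3,7-dimethylnona-2,4,6,8-tetraenoate | CCOC(=O)/C=C(C)/C=C/C=C(C)/C=C/[C@@H]1C(C)=C[C@@H](O[Si](C)(C)C(C)(C)C)CC1(C)C | intermediate
20 | (2E,4E,6E,8E)-9-{(1S,4S)-4-[(tert-butyldimethylsilyl)oxy]-2,6,6-trimethylcyclohex-2-en-1-yl}-3,7-dimethylnona-2,4,6,8-tetraen-1-ol | OC/C=C(C)/C=C/C=C(C)/C=C/[C@@H]1C(C)=C[C@@H](O[Si](C)(C)C(C)(C)C)CC1(C)C | intermediate
21 | (2E,4E,6E,8E)-9-{(1S,4S)-4-[(tert-butyldimethylsilyl)oxy]-2,6,6-trimethylcyclohex-2-en-1-yl}-3,7-dimethylnona-2,4,6,8-tetraenal | O=C/C=C(C)/C=C/C=C(C)/C=C/[C@@H]1C(C)=C[C@@H](O[Si](C)(C)C(C)(C)C)CC1(C)C | intermediate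
22 | methyl (E)-2-methylbut-2-enoate (methyl tiglate) | COC(=O)/C(C)=C/C | starting material
23 | methyl (E)-4-bromo-2-methylbut-2-enoate | COC(=O)/C(C)=C/CBr | intermediate
24 | methyl (E)-4-(diethoxyphosphoryl)-2-methylbut-2-enoate | COC(=O)/C(C)=C/CP(=O)(OCC)OCC | intermediate
25 | methyl (2E,4E,6E,8E,10E,12E)-13-{(1S,4S)-4-[(tert-butyldimethylsilyl)oxy]-2,6,6-trimethylcyclohex-2-en-1-yl}-2,6,10-trimethyltrideca-2,4,6,8,10,12-hexaenoate | COC(=O)/C(C)=C/C=C/C=C(C)/C=C/C=C(C)/C=C/[C@@H]1C(C)=C[C@@H](O[Si](C)(C)C(C)(C)C)CC1(C)C | intermediate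
26 | methyl (2E,4E,6E,8E,10E,12E)-13-[(1S,4S)-4-hydroxy-2,6,6-trimethylcyclohex-2-en-1-yl]-2,6,10-trimethyltrideca-2,4,6,8,10,12-hexaenoate | COC(=O)/C(C)=C/C=C/C=C(C)/C=C/C=C(C)/C=C/[C@@H]1C(C)=C[C@@H](O)CC1(C)C | intermediate
27 | methyl (2E,4E,6E,8E,10E,12E)-2,6,10-trimethyl-13-[(1S)-2,6,6-trimethyl-4-oxocyclohex-2-en-1-yl]trideca-2,4,6,8,10,12-hexaenoate | COC(=O)/C(C)=C/C=C/C=C(C)/C=C/C=C(C)/C=C/[C@@H]1C(C)=CC(=O)CC1(C)C | target

**Step count**
Total: 20 steps. Longest linear sequence: 17 steps (1–8, 10–15, 18–20); side branches are step 9 (boronate 14) and steps 16–17 (phosphonate 24).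

**Three steps most likely to fail, with fallbacks**

Step 3, where the two camphanates may not separate well. The fallback sets out from 6 and comes back at 8, and replaces covalent diastereomers by an enzymatic kinetic resolution. Racemic 6 is acetylated with Amano lipase PS and vinyl acetate in MTBE at 30 °C to about 50 % conversion, and ester and alcohol are separated on silica. With the CH2–CMe2 flank acting as the large group, the (4S) carbinol should react faster and give methyl (1S,4S)-4-acetoxy-2,6,6-trimethylcyclohex-2-ene-1-carboxylate F1, which K2CO3 in MeOH converts to 8. If the enzyme prefers the other enantiomer, the recovered alcohol is 8 itself.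

Step 8, a Takai reaction on a very hindered aldehyde whose α-centre could epimerise. The fallback sets out from 10 and comes back at 15, and avoids aldehyde 11 altogether. Mitsunobu thioetherification of 10 with 1-phenyl-1H-tetrazole-5-thiol (PPh3, DIAD, THF) gives 5-[({(1S,4S)-4-[(tert-butyldimethylsilyl)oxy]-2,6,6-trimethylcyclohex-2-en-1-yl}methyl)sulfanyl]-1-phenyl-1H-tetrazole F2. Oxidation with H2O2 and (NH4)6Mo7O24·4H2O in EtOH gives 5-[({(1S,4S)-4-[(tert-butyldimethylsilyl)oxy]-2,6,6-trimethylcyclohex-2-en-1-yl}methyl)sulfonyl]-1-phenyl-1H-tetrazole F3. Julia–Kocienski olefination of its anion (KN(SiMe3)2, DME, −60 °C) with commercial ethyl (E)-3-methyl-4-oxobut-2-enoate then gives diene ester 15 directly; the ring centre is β to the carbanion and cannot epimerise.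

Step 13, where the trisubstituted double bond of the phosphonate anion can scramble to a 2E/2Z mixture. The fallback sets out from 17 and comes back at 19, and replaces the olefination by a cross-coupling. Takai iodo-olefination of 17 (CrCl2, CHI3, THF–dioxane) gives tert-butyl({(1S,4S)-4-[(1E,3E,5E)-6-iodo-3-methylhexa-1,3,5-trien-1-yl]-3,5,5-trimethylcyclohex-2-en-1-yl}oxy)dimethylsilane F4. Suzuki coupling of this iodide with boronate 14 (Pd(dppf)Cl2, K3PO4, THF–H2O) gives 19, with the trisubstituted double bond taken from the geometrically defined boronate.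

**Further compounds**
F1 | step 3 | methyl (1S,4S)-4-acetoxy-2,6,6-trimethylcyclohex-2-ene-1-carboxylate | COC(=O)[C@@H]1C(C)=C[C@@H](OC(C)=O)CC1(C)C
F2 | step 8 | 5-[({(1S,4S)-4-[(tert-butyldimethylsilyl)oxy]-2,6,6-trimethylcyclohex-2-en-1-yl}methyl)sulfanyl]-1-phenyl-1H-tetrazole | c1ccc(cc1)-n2nnnc2SC[C@@H]3C(C)=C[C@@H](O[Si](C)(C)C(C)(C)C)CC3(C)C
F3 | step 8 | 5-[({(1S,4S)-4-[(tert-butyldimethylsilyl)oxy]-2,6,6-trimethylcyclohex-2-en-1-yl}methyl)sulfonyl]-1-phenyl-1H-tetrazole | O=S(=O)(C[C@@H]3C(C)=C[C@@H](O[Si](C)(C)C(C)(C)C)CC3(C)C)c2nnnn2-c1ccccc1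
F4 | step 13 | tert-butyl({(1S,4S)-4-[(1E,3E,5E)-6-iodo-3-methylhexa-1,3,5-trien-1-yl]-3,5,5-trimethylcyclohex-2-en-1-yl}oxy)dimethylsilane | I/C=C/C=C(C)/C=C/[C@@H]1C(C)=C[C@@H](O[Si](C)(C)C(C)(C)C)CC1(C)C
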